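**Plan**

- Retrosynthetic cuts, in order: the 7-O-pivaloyl helper; the chroman O–C(CH3)2 bond (back to a 3'-prenyl-4'-phenol); the C3'–CH2 and C8–CH2 bonds of both dimethylallyl units (two retro-[3,3] shifts, back to a 4'-O-(1,1-dimethylallyl) ether and a 5-O-prenyl ether); the C2–C1' bond (aryl conjugate addition to a chromone).
- Enabling feature: the ring to be closed is a dimethylallyl unit bridging the ring B oxygen (its C(CH3)2 end) and the ortho carbon C3' (its CH2 end), which is what a Claisen shift of an O-bound 1,1-dimethylallyl group followed by Markovnikov O–H addition leaves behind. The second dimethylallyl unit sits at C8, para to the 5-OH that is peri to the C4 ketone, the position a chelation-driven para-Claisen–Cope shift reaches.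
- Forward: ring A and the pyranone ring come ready-made in 5,7-dihydroxychromone, ring B from 4-bromophenol. They are joined at C2, then one cascade moves both dimethylallyl units from O to C and closes the dihydropyran ring of the chroman as the last ring. The 7-O-pivalate keeps the C8 prenyl open-chain and is removed last.
- Stereochemistry: the only stereocenter, C2 (S), is set by a rhodium/chiral bisphosphine-catalysed 1,4-addition of the ring B boronic acid to the chromone, and afterwards sees no strong base and no hot strong acid.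

Key step: step 7

Assumption: the sense of induction in step 6 is taken from the quadrant model of biaryl bisphosphine–rhodium catalysts, by which the (S)-ligand should give the 2S adduct; if a test addition shows the opposite sense, the (R)-ligand is used and nothing else changes.

**Route**

Step 1
Reactants: 1 5,7-dihydroxychromone
Product: 2 5-hydroxy-4-oxo-4H-chromen-7-yl pivalate
Conditions: PivCl (1.05 equiv), Et3N, CH2Cl2, 0 °C
Reagents that add atoms: pivaloyl chloride, CC(C)(C)C(Cl)=O
Why: Selective O-acylation of a phenol: the 7-OH is the more acidic, unhindered hydroxyl while the 5-OH is locked in a hydrogen bond to the C4 carbonyl, so one equivalent of acid chloride should give the 7-ester only, which later keeps the chromone electrophilic and blocks the 7-oxygen in step 7.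

Step 2
Reactants: 2 5-hydroxy-4-oxo-4H-chromen-7-yl pivalate; 3 3-methylbut-2-en-1-ol (prenol)
Product: 4 5-(3-methylbut-2-enyloxy)-4-oxo-4H-chromen-7-yl pivalate
Conditions: PPh3, DIAD, THF, 0 to 25 °C
Reagents that add atoms: none
Why: Mitsunobu etherification of the remaining chelated 5-OH with the primary allylic alcohol, a neutral redox condensation with close precedent on chelated 5-hydroxyflavonoids that should leave the base-labile aryl pivalate untouched.

Step 3
Reactants: 5 4-bromophenol; 6 3-chloro-3-methylbut-1-yne
Product: 7 1-bromo-4-(2-methylbut-3-yn-2-yloxy)benzene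
Conditions: CuCl2·2H2O (0.5 mol%), DBU, MeCN, 0 °C
Reagents that add atoms: none
Why: Copper-catalysed propargylic etherification: the copper acetylide of 6 loses chloride to an allenylidene-type electrophile that the phenoxide attacks at the tertiary carbon, giving the hindered tertiary aryl ether that direct alkylation cannot.

Step 4
Reactants: 7 1-bromo-4-(2-methylbut-3-yn-2-yloxy)benzene
Product: 8 1-bromo-4-(2-methylbut-3-en-2-yloxy)benzene
Conditions: H2 (1 atm), Pd/CaCO3 poisoned with Pb(OAc)2 (Lindlar catalyst), quinoline, EtOAc, 25 °C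
Reagents that add atoms: none
Why: Lindlar semi-hydrogenation should stop at the terminal alkene and leave the aryl bromide and the tertiary C–O bond alone, giving the O-bound 1,1-dimethylallyl group needed for the later Claisen shift.

Step 5
Reactants: 8 1-bromo-4-(2-methylbut-3-en-2-yloxy)benzene
Product: 11 [4-(2-methylbut-3-en-2-yloxy)phenyl]boronic acid, via aryllithium 9 (not isolated), via lithium aryltriisopropoxyborate 10 (not isolated)
Conditions: n-BuLi, THF, −78 °C; B(OiPr)3, −78 to 0 °C; aq. NH4Cl
Reagents that add atoms: triisopropyl borate, CC(C)OB(OC(C)C)OC(C)C; water, O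
Why: Bromine–lithium exchange at −78 °C is much faster than any attack on the allyl ether, the aryllithium is trapped by the borate, and the weakly acidic ammonium chloride work-up hydrolyses the borate without ionising the acid-sensitive tertiary allyl ether (lithiation–borylation).

Step 6
Reactants: 4 5-(3-methylbut-2-enyloxy)-4-oxo-4H-chromen-7-yl pivalate; 11 [4-(2-methylbut-3-en-2-yloxy)phenyl]boronic acid
Product: 12 (2S)-2-[4-(2-methylbut-3-en-2-yloxy)phenyl]-5-(3-methylbut-2-enyloxy)-4-oxochroman-7-yl pivalate
Conditions: [Rh(OH)(cod)]2 (2.5 mol%), (S)-MeO-F12-BIPHEP [(S)-6,6'-dimethoxy-2,2'-bis[bis(3,4,5-trifluorophenyl)phosphino]biphenyl, 5.5 mol%], 11 (2 equiv), toluene/H2O 10:1, 30 °C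
Reagents that add atoms: none
Why: Rhodium-catalysed asymmetric 1,4-addition of an arylboronic acid to the chromone enone (Hayashi–Miyaura reaction): the aryl–rhodium formed by transmetalation inserts the C2=C3 bond on the enone face left open by the electron-poor biaryl bisphosphine, so C2 should form as S, while the near-neutral two-phase medium at 30 °C should spare the pivalate and both allyl ethers.

Step 7
Reactants: 12 (2S)-2-[4-(2-methylbut-3-en-2-yloxy)phenyl]-5-(3-methylbut-2-enyloxy)-4-oxochroman-7-yl pivalate
Product: 15 (2S)-2-(2,2-dimethylchroman-6-yl)-5-hydroxy-8-(3-methylbut-2-enyl)-4-oxochroman-7-yl pivalate, via 8-prenyl tertiary allyl ether 13 (not isolated), via 8,3'-diprenyl phenol 14 (not isolated)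
Conditions: Eu(fod)3 (fod = 6,6,7,7,8,8,8-heptafluoro-2,2-dimethyl-3,5-octanedionate, 10 mol%), NaHCO3, PhCl, 85 °C, then 120 °C; cool, filter; Amberlyst 15 (sulfonic acid resin), 25 °C
Reagents that add atoms: none
Why: Europium chelated between the C4 carbonyl and the 5-oxygen triggers a [3,3] shift of the O-prenyl group to C6 and a following Cope [3,3] shift to C8 with re-aromatisation (13), at 120 °C the O-bound 1,1-dimethylallyl group of ring B undergoes an aromatic Claisen [3,3] shift to C3' (14), and the sulfonic acid resin then protonates the C3' prenyl alkene at its CH carbon so that the neighbouring 4'-OH captures the tertiary cation. The closest known reaction types are the europium-catalysed para-Claisen–Cope rearrangement of 5-O-prenyl flavonoids, the thermal Claisen rearrangement of aryl 1,1-dimethylallyl ethers and the acid-catalysed cyclisation of ortho-prenylphenols to 2,2-dimethylchromans. The dihydropyran ring of the chroman closes by cationic Markovnikov hydroalkoxylation in the 6-endo-trig mode, forming the O–C(CH3)2 bond. No new stereocenter arises, and C2 should be kept because the medium holds no soluble base and meets strong acid only at 25 °C. Three selectivities are needed: C8 over C6 in ring A, which the Cope step out of the crowded C6 dienone under the chelating catalyst should secure; none in ring B, whose two ortho carbons are equivalent; and closure of the ring B prenyl only, which is secured because the C8 prenyl is flanked by the ring oxygen and the 7-O-pivalate and has no free hydroxyl within reach.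

Step 8
Reactants: 15 (2S)-2-(2,2-dimethylchroman-6-yl)-5-hydroxy-8-(3-methylbut-2-enyl)-4-oxochroman-7-yl pivalate
Product: 16 Euchrenone a16
Conditions: K2CO3 (1.5 equiv), MeOH, 0 °C; aq. NH4Cl
Reagents that add atoms: none
Why: Base-mediated methanolysis (transesterification) of an aryl ester whose leaving phenoxide is para to the ketone and therefore activated, so that even the pivalate should cleave at 0 °C, where the 5,7-dioxygenated flavanone, having no free 4'-OH, should not open to the chalcone and C2 should stay S.

**Compound list**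

1 | 5,7-dihydroxy-4H-chromen-4-one (5,7-dihydroxychromone) | O=c1ccoc2cc(O)cc(O)c12 | starting material
2 | 5-hydroxy-4-oxo-4H-chromen-7-yl pivalate | O=c1ccoc2cc(OC(=O)C(C)(C)C)cc(O)c12 | intermediate
3 | 3-methylbut-2-en-1-ol (prenol) | CC(C)=CCO | starting material
4 | 5-(3-methylbut-2-enyloxy)-4-oxo-4H-chromen-7-yl pivalate | O=c1ccoc2cc(OC(=O)C(C)(C)C)cc(OCC=C(C)C)c12 | intermediate
5 | 4-bromophenol | Oc1ccc(Br)cc1 | starting material
6 | 3-chloro-3-methylbut-1-yne | C#CC(C)(C)Cl | starting material
7 | 1-bromo-4-(2-methylbut-3-yn-2-yloxy)benzene | C#CC(C)(C)Oc1ccc(Br)cc1 | intermediate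
8 | 1-bromo-4-(2-methylbut-3-en-2-yloxy)benzene | C=CC(C)(C)Oc1ccc(Br)cc1 | intermediate
9 | [4-(2-methylbut-3-en-2-yloxy)phenyl]lithium (formed in the flask) | [Li]c1ccc(OC(C)(C)C=C)cc1 | intermediate
10 | lithium triisopropoxy[4-(2-methylbut-3-en-2-yloxy)phenyl]borate (formed in the flask) | [Li+].CC(C)O[B-](OC(C)C)(OC(C)C)c1ccc(OC(C)(C)C=C)cc1 | intermediate
11 | [4-(2-methylbut-3-en-2-yloxy)phenyl]boronic acid | OB(O)c1ccc(OC(C)(C)C=C)cc1 | intermediate
12 | (2S)-2-[4-(2-methylbut-3-en-2-yloxy)phenyl]-5-(3-methylbut-2-enyloxy)-4-oxochroman-7-yl pivalate | CC(C)=CCOc1cc(OC(=O)C(C)(C)C)cc2O[C@H](c3ccc(OC(C)(C)C=C)cc3)CC(=O)c12 | intermediate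
13 | (2S)-5-hydroxy-2-[4-(2-methylbut-3-en-2-yloxy)phenyl]-8-(3-methylbut-2-enyl)-4-oxochroman-7-yl pivalate (formed in the flask) | CC(C)=CCc1c(OC(=O)C(C)(C)C)cc(O)c2c1O[C@H](c1ccc(OC(C)(C)C=C)cc1)CC2=O | intermediate
14 | (2S)-5-hydroxy-2-[4-hydroxy-3-(3-methylbut-2-enyl)phenyl]-8-(3-methylbut-2-enyl)-4-oxochroman-7-yl pivalate (formed in the flask) | CC(C)=CCc1c(OC(=O)C(C)(C)C)cc(O)c2c1O[C@H](c1ccc(O)c(CC=C(C)C)c1)CC2=O | intermediate
15 | (2S)-2-(2,2-dimethylchroman-6-yl)-5-hydroxy-8-(3-methylbut-2-enyl)-4-oxochroman-7-yl pivalate | CC(C)=CCc1c(OC(=O)C(C)(C)C)cc(O)c2c1O[C@H](c1ccc3c(c1)CCC(C)(C)O3)CC2=O | intermediate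
16 | Euchrenone a16, (2S)-2-(2,2-dimethylchroman-6-yl)-5,7-dihydroxy-8-(3-methylbut-2-enyl)chroman-4-one | CC(C)=CCc1c(O)cc(O)c2c1O[C@H](c1ccc3c(c1)CCC(C)(C)O3)CC2=O | target

**Count**

Total steps: 8. Longest linear sequence: 6 steps (steps 3, 4, 5, 6, 7, 8); the chromone branch (steps 1 and 2) joins at step 6.

**Steps most likely to fail**

Step 7. What may go wrong: the tertiary 1,1-dimethylallyl group is lost from the ring B oxygen as isoprene under Lewis acid and heat before it can shift to C3', and the 120 °C stage puts thermal stress on C2 once the 4'-OH is free. The fallback puts the ring B prenyl on carbon by phenoxide C-alkylation instead of sigmatropic transfer. It sets out from 5 and 4 and comes back to the route at 14. 4-Bromophenol 5 is ortho-C-prenylated as its sodium salt (NaH, 1-bromo-3-methylbut-2-ene, toluene, 25 °C) to 4-bromo-2-(3-methylbut-2-enyl)phenol F1. Silylation (TBSCl, imidazole, DMF) gives (4-bromo-2-(3-methylbut-2-enyl)phenoxy)(tert-butyl)dimethylsilane F2. Bromine–lithium exchange and borylation as in step 5 lead through [4-(tert-butyldimethylsilyloxy)-3-(3-methylbut-2-enyl)phenyl]lithium F3 and lithium [4-(tert-butyldimethylsilyloxy)-3-(3-methylbut-2-enyl)phenyl]triisopropoxyborate F4 (neither isolated) to [4-(tert-butyldimethylsilyloxy)-3-(3-methylbut-2-enyl)phenyl]boronic acid F5. Addition of F5 to chromone 4 under the conditions of step 6 should give (2S)-2-[4-(tert-butyldimethylsilyloxy)-3-(3-methylbut-2-enyl)phenyl]-5-(3-methylbut-2-enyloxy)-4-oxochroman-7-yl pivalate F6. Eu(fod)3 and NaHCO3 in PhCl at 85 °C then move only the ring A prenyl to C8, giving (2S)-2-[4-(tert-butyldimethylsilyloxy)-3-(3-methylbut-2-enyl)phenyl]-5-hydroxy-8-(3-methylbut-2-enyl)-4-oxochroman-7-yl pivalate F7. HF·pyridine in THF at 0 °C frees the 4'-phenol to give 14, which the resin stage of step 7 alone closes to 15.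

Step 6. What may go wrong: insertion of the electron-rich 5-alkoxychromone into the phosphine-bound aryl–rhodium is sluggish, so protodeboronation of the electron-rich boronic acid takes over, or the facial selectivity is poor. The fallback separates bond formation from stereocontrol. It sets out from 4 and 11 and comes back at 12. The more active phosphine-free catalyst [Rh(OH)(cod)]2 (dioxane/H2O, 30 °C) should give racemic 2-[4-(2-methylbut-3-en-2-yloxy)phenyl]-5-(3-methylbut-2-enyloxy)-4-oxochroman-7-yl pivalate F8. Kinetic resolution by asymmetric transfer hydrogenation (RuCl(p-cymene)(TsDPEN), the enantiomer that consumes the 2R ketone, HCO2H/Et3N, 25 °C, stopped near half conversion) should reduce the 2R ketone to (2R,4R)-4-hydroxy-2-[4-(2-methylbut-3-en-2-yloxy)phenyl]-5-(3-methylbut-2-enyloxy)chroman-7-yl pivalate F9. F9 is removed by chromatography and the unreduced 2S ketone is 12.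

Step 8. What may go wrong: base-induced opening of the pyranone ring to the chalcone (loss of the C2 configuration) competes with slow methanolysis of the hindered ester. The fallback replaces alkoxide solvolysis by enzymatic hydrolysis at neutral pH. It sets out from 15 and comes back at 16. A carboxylesterase (pig liver esterase) in phosphate buffer pH 7 with acetone as co-solvent at 30 °C should hydrolyse the aryl pivalate, a substrate type this enzyme class is known to accept, without any base reaching C3. No new compound is made on the way.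

**Further compounds**

F1 | step 7 | 4-bromo-2-(3-methylbut-2-enyl)phenol | CC(C)=CCc1cc(Br)ccc1O
F2 | step 7 | (4-bromo-2-(3-methylbut-2-enyl)phenoxy)(tert-butyl)dimethylsilane | CC(C)=CCc1cc(Br)ccc1O[Si](C)(C)C(C)(C)C
F3 | step 7 | [4-(tert-butyldimethylsilyloxy)-3-(3-methylbut-2-enyl)phenyl]lithium | [Li]c1ccc(O[Si](C)(C)C(C)(C)C)c(CC=C(C)C)c1
F4 | step 7 | lithium [4-(tert-butyldimethylsilyloxy)-3-(3-methylbut-2-enyl)phenyl]triisopropoxyborate | [Li+].CC(C)O[B-](OC(C)C)(OC(C)C)c1ccc(O[Si](C)(C)C(C)(C)C)c(CC=C(C)C)c1
F5 | step 7 | [4-(tert-butyldimethylsilyloxy)-3-(3-methylbut-2-enyl)phenyl]boronic acid | OB(O)c1ccc(O[Si](C)(C)C(C)(C)C)c(CC=C(C)C)c1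
F6 | step 7 | (2S)-2-[4-(tert-butyldimethylsilyloxy)-3-(3-methylbut-2-enyl)phenyl]-5-(3-methylbut-2-enyloxy)-4-oxochroman-7-yl pivalate | CC(C)=CCOc1cc(OC(=O)C(C)(C)C)cc2O[C@H](c3ccc(O[Si](C)(C)C(C)(C)C)c(CC=C(C)C)c3)CC(=O)c12
F7 | step 7 | (2S)-2-[4-(tert-butyldimethylsilyloxy)-3-(3-methylbut-2-enyl)phenyl]-5-hydroxy-8-(3-methylbut-2-enyl)-4-oxochroman-7-yl pivalate | CC(C)=CCc1c(OC(=O)C(C)(C)C)cc(O)c2c1O[C@H](c1ccc(O[Si](C)(C)C(C)(C)C)c(CC=C(C)C)c1)CC2=O
F8 | step 6 | racemic 2-[4-(2-methylbut-3-en-2-yloxy)phenyl]-5-(3-methylbut-2-enyloxy)-4-oxochroman-7-yl pivalate | CC(C)=CCOc1cc(OC(=O)C(C)(C)C)cc2OC(c3ccc(OC(C)(C)C=C)cc3)CC(=O)c12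
F9 | step 6 | (2R,4R)-4-hydroxy-2-[4-(2-methylbut-3-en-2-yloxy)phenyl]-5-(3-methylbut-2-enyloxy)chroman-7-yl pivalate | CC(C)=CCOc1cc(OC(=O)C(C)(C)C)cc2O[C@@H](c3ccc(OC(C)(C)C=C)cc3)C[C@@H](O)c12
F0 | step 8 | none | none
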